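## The problem

Compound 24 is a 2,8-dioxabicyclo[3.2.1]octane. Its ketal carbon C1 carries the side chain, O8 is the one-atom bridge, C6–C7 is a plain ethano bridge, and the O2–C3–C4 bridge plus bridgehead C5 carry three carboxyl groups and a tertiary hydroxyl on three contiguous stereocentres, two of them (C4, C5) fully substituted. C1 is a ketal centre and is dictated by the bicycle once C3–C5 are in place. C5 can control C4 and C3 if they are created on a ring that contains it. The side-chain centre C5' is too remote to steer the core or be steered by it, so it must be bought as a single enantiomer, and any error at C5 then appears as a diastereomer of the whole molecule. The E-trisubstituted C3'=C4' alkene rules out ozone, hydrogenation, electrophilic oxidants and long exposure to strong protic acid. C3–H (α to a carboxyl and to the ketal oxygen) can epimerise, and the β-hydroxy acid array can undergo retro-aldol cleavage under forcing base. The enabling feature is that C1 bears two oxygens and O2–C3 is, at the right oxidation level, the C=O of a glyoxylate. If the second oxygen of C1 sits on C4 instead of C5, the skeleton is a 6,8-dioxabicyclo[3.2.1]octane whose dioxolane ring C1–O–C4–C3–O2 is the [3+2] adduct of a C1–O–C4 carbonyl ylide with O2=C3. Because C4 and C5 are both oxygenated and C6/C7 are unfunctionalised, that ylide comes from a simple keto diazo ester and the two ketals are one acid equilibration apart.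

## Retrosynthesis

**24 from 23.** Only the two ethyl ester C–O bonds at C3 and C5 are cut. Diester acid 23 is preferred to a uniform triester because the C4 carboxyl, wedged between C3 and the quaternary C5, would be the slowest to saponify. It is therefore carried as a tert-butyl ester that the ketal chemistry removes anyway. The forward step has to hydrolyse two α-alkoxy esters without touching C3–H.

**23 from 20.** The C1–O8 bond is cut and C1 is reconnected to the C4 oxygen, giving the isomeric 6,8-dioxabicyclo[3.2.1]octane 20 with C5–O as a trimethylsilyl ether and C4 as a tert-butyl ester. This transposition converts a skeleton with no obvious cycloaddition retron into one that has it, and costs no extra step because desilylation, tert-butyl cleavage and equilibration (through 21 and 22) share one acid treatment. The forward reaction must favour the 2,8-ketal thermodynamically and spare the side-chain alkene.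

**20 from 17 and 18.** C1–O2, C3–C4 and the C4–O bond are cut together. This gives ethyl glyoxylate 18 and the acyclic keto diazo ester 17 by way of carbonyl ylide 19. Cutting C3–C4 alone (an aldol) would leave both C3 and C4 to be controlled separately. Cutting at C6/C7 would force unsaturation into the ethano bridge. The chosen cut removes both rings and three stereocentres and leaves one stereocentre, C5. The forward step asks for ketone capture of the carbenoid, glyoxylate approach anti to the C5 silyloxy group, and an exo ester.

**17 from 14 and 15 (through 16).** The C4–C5 bond is cut as an aldol addition of tert-butyl diazoacetate 15 to the α-keto ester of 14, followed by silylation. Diazo transfer onto an unactivated C4 methylene is not workable, so this is the only direct entry to the α-diazo-β-hydroxy ester. Enantiocontrol at C5 is the soft spot of the plan and is strengthened in three ways: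
- The electrophile is an α-keto ester, the class for which chiral N,N'-dioxide–Sc(OTf)3 complexes catalyse this very addition through two-point binding.
- The chelating ester is kept small (ethyl).
- Because C5' is already present, the C5 epimer of 16 is a diastereomer, so purity can be read and if necessary restored before C5 is asked to steer the cycloaddition.

**14 from 11 and 12 (through 13).** The C5–C6 bond is cut as a conjugate addition of the acyl-anion equivalent 12 to vinyl ketone 11, then unmasking. The 1,4-relationship of the C1 and C5 carbonyls demands one umpolung, and the dithiane ester delivers the α-keto ester carbon with its ester attached. The unmasking must leave the alkene alone.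

**11 from 8 and 10 (through 9).** The C1–C7 bond is cut. Ester 8 becomes Weinreb amide 9, which accepts vinylmagnesium bromide 10 once. This is a standard two-step conversion of an ester to an enone.

**8 from 5 and 6 (through 7).** The C1'–C2' bond and the C3'=C4' alkene are cut together by a Johnson–Claisen transform. One pericyclic step then installs the E-trisubstituted alkene and the two-carbon ester arm, and removes the need to control the carbinol centre of allylic alcohol 5. A Wittig approach would need a later two-carbon homologation.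

**5 from 1 and 3 (through 2 and 4).** The C3'–C4' bond is cut. Commercial acid 1 supplies C5' as its Weinreb amide 2, which takes isopropenylmagnesium bromide 3 to give enone 4. 1,2-Reduction then gives 5.

## Roads not taken

**Alternative 1:** The cut is C1=C7, followed by a transannular C1–O8 ketalisation. In the substrate A1, C1 is the carbonyl of an ester on the C3 oxygen, C5 carries an allyl group, C4/C5 are an acetonide and the three carboxyls are silyl-protected primary alcohols. The titanium alkylidene made from TiCl4, Zn, PbCl2, TMEDA and CH3CHBr2 would join the terminal alkene to the ester carbonyl and close the oxepene enol ether A2. Mild acid would then add the C5 hydroxyl across the enol ether.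
- Merits: the correct ketal forms kinetically with no equilibrium and little acid, and the C3–C5 array is independent of any catalytic asymmetric step. In these two respects this road is better than the chosen one.
- Weak points: all three carboxyls must be raised from the alcohol level at the end, next to a trisubstituted alkene and a tertiary alcohol. A large excess of low-valent titanium must act on a hindered ester beside quaternary C4. The triol with two tetrasubstituted centres needs its own long synthesis.
- Against this, the chosen plan has carboxyls at the right oxidation level from the start and makes two rings, three bonds and three stereocentres in one step.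

**Alternative 2:** The cut is C3–C4. In A3, C1 is already a mixed ketal (tetrahydrofuran ring through the C5 oxygen, methyl glycolate on the other oxygen) and C4 is a keto ester. KN(SiMe3)2 would enolise the glycolate and the enolate would add to the C4 ketone, closing the 1,3-dioxane and giving the trimethyl ester A4.
- Merits: the 2,8-skeleton appears directly, with no diazo compound and no late acid exposure of the alkene. On that last point it is better than the chosen plan.
- Weak points: only one C1 epimer of A3 can cyclise, and it must be made by ketalisation beside a hydrate-prone vicinal dicarbonyl. The aldol sets C3 and C4 at once and is reversible. C5 still needs the same asymmetric construction. The C4 methyl ester would be the hardest to hydrolyse.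
- Against this, the chosen plan has a concerted cycloaddition that fixes C3 and C4 relative to C5, and an acid-labile C4 ester.

**Alternative 3:** The cuts are C5–O8, C1–C7 and C5–C6. In A5 the diazo group is on C5 and C1 is an ester carbonyl on the C3 oxygen. Rh2(OAc)4 would give a carbenoid that the ester oxygen captures (closing the 1,3-dioxane), and the ylide would add ethynyl p-tolyl sulfone A6 to give A7.
- Merits: the 2,8-ketal forms directly. C3 and C4 can come from the chiral pool, so the absolute configuration is more secure than in the chosen plan. Three tert-butyl esters fall in one acid step.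
- Weak points for this target: A7 has a C6=C7 double bond and a sulfonyl group, whereas 24 has two methylenes. Desulfonylation and saturation must then be done in the presence of the side-chain alkene. Ester carbonyls are also poorer ylide partners than ketones.
- Against this, the chosen plan has C6/C7 at the right level from the start, no reductions near the alkene, and a dipolarophile that brings the C3 carboxyl ready-made.

Key step: step 11

Assumption: the sense of induction of the chiral scandium catalyst in step 9 is taken to be selectable through the ligand antipode (both derive from commercial pipecolic acid enantiomers); the one giving the 3R carbinol is used. Target locants (C1–C7, O2, O8; side chain C1'–C6') are used for the corresponding atoms of all precursors.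

## Route

Step 1
Reactants: 1 (2S)-2-methyl-3-phenylpropanoic acid
Product: 2 (2S)-N-methoxy-N,2-dimethyl-3-phenylpropanamide
Conditions: MeNH(OMe)·HCl, EDC·HCl, HOBt (cat.), iPr2NEt, CH2Cl2, 0 °C → rt
Reagents that add atoms: N,O-dimethylhydroxylamine hydrochloride, CNOC.Cl
Why: Carbodiimide amide coupling; with HOBt the activated acid is short-lived, so the α-centre should not epimerise, and the Weinreb amide prepares the single addition of step 2.

Step 2
Reactants: 2 (2S)-N-methoxy-N,2-dimethyl-3-phenylpropanamide; 3 isopropenylmagnesium bromide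
Product: 4 (4S)-2,4-dimethyl-5-phenylpent-1-en-3-one
Conditions: 3 (1.5 equiv), THF, 0 °C; cold aq. NH4Cl
Reagents that add atoms: isopropenylmagnesium bromide (3), CC(=C)[Mg]Br
Why: Weinreb ketone synthesis; the chelated magnesium adduct persists until the quench, so the Grignard reagent adds once and the α-methyl centre is not exposed to base as a ketone.

Step 3
Reactants: 4 (4S)-2,4-dimethyl-5-phenylpent-1-en-3-one
Product: 5 (4S)-2,4-dimethyl-5-phenylpent-1-en-3-ol (both C3 epimers)
Conditions: NaBH4, CeCl3·7H2O, MeOH, −78 → 0 °C
Reagents that add atoms: none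
Why: Luche reduction gives clean 1,2-hydride delivery to the enone at low temperature without touching C4; the new carbinol centre need not be controlled because step 4 destroys it.

Step 4
Reactants: 5 (4S)-2,4-dimethyl-5-phenylpent-1-en-3-ol; 6 triethyl orthoacetate
Product: 8 ethyl (4E,6S)-4,6-dimethyl-7-phenylhept-4-enoate, via ketene acetal 7 (not isolated)
Conditions: 6 (6 equiv), EtCO2H (cat.), 140 °C, EtOH distilled off
Reagents that add atoms: triethyl orthoacetate (6), CCOC(C)(OCC)OCC
Why: Johnson–Claisen rearrangement; in the chair transition state of 7 the CH(CH3)CH2Ph group sits equatorial (the 2-methyl group penalises the axial alternative), so the new trisubstituted alkene should be E, and the S centre becomes allylic and is not touched.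

Step 5
Reactants: 8 ethyl (4E,6S)-4,6-dimethyl-7-phenylhept-4-enoate
Product: 9 (4E,6S)-N-methoxy-N,4,6-trimethyl-7-phenylhept-4-enamide
Conditions: MeNH(OMe)·HCl, iPrMgCl, THF, −20 → 0 °C
Reagents that add atoms: N,O-dimethylhydroxylamine hydrochloride, CNOC.Cl
Why: Direct aminolysis of the ester by the chloromagnesium amide of N,O-dimethylhydroxylamine (Weinreb amide formation), with no need to pass through the free acid.

Step 6
Reactants: 9 (4E,6S)-N-methoxy-N,4,6-trimethyl-7-phenylhept-4-enamide; 10 vinylmagnesium bromide
Product: 11 (6E,8S)-6,8-dimethyl-9-phenylnona-1,6-dien-3-one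
Conditions: 10 (1.5 equiv), THF, −78 → 0 °C; inverse quench into cold 1 M HCl
Reagents that add atoms: vinylmagnesium bromide (10), C=C[Mg]Br
Why: Weinreb ketone synthesis with a vinyl Grignard reagent forms C1–C7; the acidic inverse quench keeps liberated MeNH(OMe) from adding to the new enone.

Step 7
Reactants: 11 (6E,8S)-6,8-dimethyl-9-phenylnona-1,6-dien-3-one; 12 ethyl 1,3-dithiane-2-carboxylate
Product: 13 ethyl 2-[(6E,8S)-6,8-dimethyl-3-oxo-9-phenylnon-6-en-1-yl]-1,3-dithiane-2-carboxylate
Conditions: 12 (1.1 equiv), t-BuOK (10 mol%), THF, −20 → 0 °C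
Reagents that add atoms: ethyl 1,3-dithiane-2-carboxylate (12), CCOC(=O)C1SCCCS1
Why: Michael addition of a Corey–Seebach-type acyl-anion equivalent; the soft ester-stabilised dithianyl anion adds 1,4 to the unhindered vinyl ketone to form C5–C6, and the product enolate regenerates the base.

Step 8
Reactants: 13 ethyl 2-[(6E,8S)-6,8-dimethyl-3-oxo-9-phenylnon-6-en-1-yl]-1,3-dithiane-2-carboxylate
Product: 14 ethyl (8E,10S)-8,10-dimethyl-2,5-dioxo-11-phenylundec-8-enoate
Conditions: PhI(OCOCF3)2 (1.5 equiv), NaHCO3, MeCN/H2O (9:1), 0 °C
Reagents that add atoms: water, O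
Why: Oxidative dethioketalisation with a trivalent iodine reagent; sulfur is far more nucleophilic than the isolated alkene, and the bicarbonate buffer should prevent acid-induced Paal–Knorr closure of the 1,4-dicarbonyl product to a furan.

Step 9
Reactants: 14 ethyl (8E,10S)-8,10-dimethyl-2,5-dioxo-11-phenylundec-8-enoate; 15 tert-butyl diazoacetate
Product: 16 1-tert-butyl 4-ethyl (3R)-2-diazo-3-[(6E,8S)-6,8-dimethyl-3-oxo-9-phenylnon-6-en-1-yl]-3-hydroxybutanedioate
Conditions: 15 (1.5 equiv), Sc(OTf)3 (5 mol%), C2-symmetric N,N'-dioxide of propane-1,3-diyl-bridged pipecolic acid 2,6-diisopropylanilide (6 mol%), CH2Cl2, 0 °C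
Reagents that add atoms: tert-butyl diazoacetate (15), CC(C)(C)OC(=O)C=[N+]=[N-]
Why: Catalytic enantioselective aldol-type addition of a diazoacetate to an α-keto ester; the 1,2-dicarbonyl chelates the chiral trivalent scandium complex, which exposes one face of the C5 carbonyl to the nucleophilic diazo carbon and sets C5 as R, while the isolated C1 ketone neither chelates nor competes as an electrophile.

Step 10
Reactants: 16 1-tert-butyl 4-ethyl (3R)-2-diazo-3-[(6E,8S)-6,8-dimethyl-3-oxo-9-phenylnon-6-en-1-yl]-3-hydroxybutanedioate
Product: 17 1-tert-butyl 4-ethyl (3R)-2-diazo-3-[(6E,8S)-6,8-dimethyl-3-oxo-9-phenylnon-6-en-1-yl]-3-[(trimethylsilyl)oxy]butanedioate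
Conditions: 1-(trimethylsilyl)imidazole (2 equiv), CH2Cl2, rt
Reagents that add atoms: 1-(trimethylsilyl)imidazole, C[Si](C)(C)n1ccnc1
Why: Silylation of the hindered tertiary alcohol with a neutral, powerful silyl donor; no acid is generated, so the diazo group survives, and the small silyl group falls off in step 12.

Step 11
Reactants: 17 1-tert-butyl 4-ethyl (3R)-2-diazo-3-[(6E,8S)-6,8-dimethyl-3-oxo-9-phenylnon-6-en-1-yl]-3-[(trimethylsilyl)oxy]butanedioate; 18 ethyl glyoxylate
Product: 20 1-tert-butyl 2,7-diethyl (1S,2R,5S,7S)-5-[(3E,5S)-3,5-dimethyl-6-phenylhex-3-en-1-yl]-2-[(trimethylsilyl)oxy]-6,8-dioxabicyclo[3.2.1]octane-1,2,7-tricarboxylate, via carbonyl ylide 19 (not isolated)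
Conditions: Rh2(OAc)4 (2 mol%), 18 (3 equiv, freshly distilled), PhMe, 110 °C, slow addition of 17
Reagents that add atoms: ethyl glyoxylate (18), CCOC(=O)C=O
Why: Rh2(OAc)4 extrudes N2 from 17 to give a C4 rhodium carbenoid, and the lone pair of the C1 ketone oxygen attacks it (C4–O bond; six-membered ring, a 6-exo closure with respect to the carbon–rhodium bond) to release the cyclic carbonyl ylide 19. The ylide is trapped by the aldehyde C=O of 18 in a concerted suprafacial [3+2] cycloaddition that forms C1–O2 and C3–C4 together and so closes the five-membered dioxolane ring. The closest known reaction type is the tandem rhodium-carbenoid carbonyl ylide formation/1,3-dipolar cycloaddition of diazo ketones with aldehydes, glyoxylates being among the best dipolarophiles. Regiochemistry follows the polarity of the dipole: the ester-stabilised, nucleophilic C4 terminus bonds to the aldehyde carbon and the oxocarbenium-like C1 to its oxygen. C1 and C4 become bridgeheads, so their relative configuration is fixed by the bicycle and their absolute sense by the face attacked; C5 controls this, because its silyloxy group takes the pseudoaxial position next to the electron-rich C4 and shields that face, so 18 adds anti to it. C3 is set by the exo orientation of the glyoxylate ester, away from the C5–C6–C7 bridge. The step needs intramolecular capture of the carbenoid by the ketone to outrun its reaction with 18, which the six-membered geometry and slow addition of 17 should secure, and no 1,2-hydride shift can compete because C5 is fully substituted. One event therefore builds two rings, three skeletal bonds and three stereocentres.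

Step 12
Reactants: 20 1-tert-butyl 2,7-diethyl (1S,2R,5S,7S)-5-[(3E,5S)-3,5-dimethyl-6-phenylhex-3-en-1-yl]-2-[(trimethylsilyl)oxy]-6,8-dioxabicyclo[3.2.1]octane-1,2,7-tricarboxylate
Product: 23 (1S,3S,4S,5R)-1-[(3E,5S)-3,5-dimethyl-6-phenylhex-3-en-1-yl]-3,5-bis(ethoxycarbonyl)-4-hydroxy-2,8-dioxabicyclo[3.2.1]octane-4-carboxylic acid, via hydroxy triester 21 (not isolated), via hydroxy acid 22 (not isolated)
Conditions: TFA/CH2Cl2/H2O (20:10:1), 0 °C → rt, followed by HPLC and stopped at equilibrium; recovered 22 resubmitted
Reagents that add atoms: none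
Why: Acid-mediated desilylation, tert-butyl ester cleavage and ketal transposition; ionisation of the C1–O(C4) bond gives an oxocarbenium ion that the C5 hydroxyl recaptures, and the equilibrium is expected to favour the 2,8-ketal, whose C3 and C4 carboxyl groups are equatorial on a chair 1,3-dioxane. C3, C4 and C5 are not touched and C1 is dictated by the bicycle.

Step 13
Reactants: 23 (1S,3S,4S,5R)-1-[(3E,5S)-3,5-dimethyl-6-phenylhex-3-en-1-yl]-3,5-bis(ethoxycarbonyl)-4-hydroxy-2,8-dioxabicyclo[3.2.1]octane-4-carboxylic acid
Product: 24 (1S,3S,4S,5R)-1-[(3E,5S)-3,5-dimethyl-6-phenylhex-3-en-1-yl]-4-hydroxy-2,8-dioxabicyclo[3.2.1]octane-3,4,5-tricarboxylic acid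
Conditions: KOH (1 M aq., 6 equiv), THF, rt → 40 °C; then 1 M HCl to pH 2; reverse-phase chromatography
Reagents that add atoms: potassium hydroxide, [K+].[OH-]
Why: Saponification of two α-alkoxy ethyl esters, which are activated towards hydroxide; once the C3 carboxylate is formed it no longer enolises, so C3 should keep its configuration, and acidification liberates the triacid.

## Compound list

1 | (2S)-2-methyl-3-phenylpropanoic acid | OC(=O)[C@@H](C)Cc1ccccc1 | starting material
2 | (2S)-N-methoxy-N,2-dimethyl-3-phenylpropanamide | CON(C)C(=O)[C@@H](C)Cc1ccccc1 | intermediate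
3 | isopropenylmagnesium bromide | CC(=C)[Mg]Br | starting material
4 | (4S)-2,4-dimethyl-5-phenylpent-1-en-3-one | CC(=C)C(=O)[C@@H](C)Cc1ccccc1 | intermediate
5 | (4S)-2,4-dimethyl-5-phenylpent-1-en-3-ol (both C3 epimers) | CC(=C)C(O)[C@@H](C)Cc1ccccc1 | intermediate
6 | triethyl orthoacetate | CCOC(C)(OCC)OCC | starting material
7 | ketene acetal {(2S)-3-[(1-ethoxyethenyl)oxy]-2,4-dimethylpent-4-en-1-yl}benzene (not isolated) | C=C(OCC)OC(C(C)=C)[C@@H](C)Cc1ccccc1 | intermediate
8 | ethyl (4E,6S)-4,6-dimethyl-7-phenylhept-4-enoate | C/C(=C\[C@@H](C)Cc1ccccc1)CCC(=O)OCC | intermediate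
9 | (4E,6S)-N-methoxy-N,4,6-trimethyl-7-phenylhept-4-enamide | C/C(=C\[C@@H](C)Cc1ccccc1)CCC(=O)N(C)OC | intermediate
10 | vinylmagnesium bromide | C=C[Mg]Br | starting material
11 | (6E,8S)-6,8-dimethyl-9-phenylnona-1,6-dien-3-one | C/C(=C\[C@@H](C)Cc1ccccc1)CCC(=O)C=C | intermediate
12 | ethyl 1,3-dithiane-2-carboxylate | CCOC(=O)C1SCCCS1 | starting material
13 | ethyl 2-[(6E,8S)-6,8-dimethyl-3-oxo-9-phenylnon-6-en-1-yl]-1,3-dithiane-2-carboxylate | C/C(=C\[C@@H](C)Cc1ccccc1)CCC(=O)CCC1(C(=O)OCC)SCCCS1 | intermediate
14 | ethyl (8E,10S)-8,10-dimethyl-2,5-dioxo-11-phenylundec-8-enoate | C/C(=C\[C@@H](C)Cc1ccccc1)CCC(=O)CCC(=O)C(=O)OCC | intermediate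
15 | tert-butyl diazoacetate | CC(C)(C)OC(=O)C=[N+]=[N-] | starting material
16 | 1-tert-butyl 4-ethyl (3R)-2-diazo-3-[(6E,8S)-6,8-dimethyl-3-oxo-9-phenylnon-6-en-1-yl]-3-hydroxybutanedioate | C/C(=C\[C@@H](C)Cc1ccccc1)CCC(=O)CC[C@](O)(C(=O)OCC)C(=[N+]=[N-])C(=O)OC(C)(C)C | intermediate
17 | 1-tert-butyl 4-ethyl (3R)-2-diazo-3-[(6E,8S)-6,8-dimethyl-3-oxo-9-phenylnon-6-en-1-yl]-3-[(trimethylsilyl)oxy]butanedioate | C/C(=C\[C@@H](C)Cc1ccccc1)CCC(=O)CC[C@](O[Si](C)(C)C)(C(=O)OCC)C(=[N+]=[N-])C(=O)OC(C)(C)C | intermediate
18 | ethyl glyoxylate | CCOC(=O)C=O | starting material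
19 | cyclic carbonyl ylide, (3R)-2-(tert-butoxycarbonyl)-6-[(3E,5S)-3,5-dimethyl-6-phenylhex-3-en-1-yl]-3-(ethoxycarbonyl)-3-[(trimethylsilyl)oxy]-4,5-dihydro-3H-pyran-1-ium-2-ide (not isolated) | C/C(=C\[C@@H](C)Cc1ccccc1)CCC1=[O+][C-](C(=O)OC(C)(C)C)[C@@](O[Si](C)(C)C)(C(=O)OCC)CC1 | intermediate
20 | 1-tert-butyl 2,7-diethyl (1S,2R,5S,7S)-5-[(3E,5S)-3,5-dimethyl-6-phenylhex-3-en-1-yl]-2-[(trimethylsilyl)oxy]-6,8-dioxabicyclo[3.2.1]octane-1,2,7-tricarboxylate | C/C(=C\[C@@H](C)Cc1ccccc1)CC[C@@]12CC[C@](O[Si](C)(C)C)(C(=O)OCC)[C@@](C(=O)OC(C)(C)C)(O1)[C@@H](C(=O)OCC)O2 | intermediate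
21 | 1-tert-butyl 2,7-diethyl (1S,2R,5S,7S)-5-[(3E,5S)-3,5-dimethyl-6-phenylhex-3-en-1-yl]-2-hydroxy-6,8-dioxabicyclo[3.2.1]octane-1,2,7-tricarboxylate (not isolated) | C/C(=C\[C@@H](C)Cc1ccccc1)CC[C@@]12CC[C@](O)(C(=O)OCC)[C@@](C(=O)OC(C)(C)C)(O1)[C@@H](C(=O)OCC)O2 | intermediate
22 | (1S,2R,5S,7S)-5-[(3E,5S)-3,5-dimethyl-6-phenylhex-3-en-1-yl]-2,7-bis(ethoxycarbonyl)-2-hydroxy-6,8-dioxabicyclo[3.2.1]octane-1-carboxylic acid (not isolated) | C/C(=C\[C@@H](C)Cc1ccccc1)CC[C@@]12CC[C@](O)(C(=O)OCC)[C@@](C(=O)O)(O1)[C@@H](C(=O)OCC)O2 | intermediate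
23 | (1S,3S,4S,5R)-1-[(3E,5S)-3,5-dimethyl-6-phenylhex-3-en-1-yl]-3,5-bis(ethoxycarbonyl)-4-hydroxy-2,8-dioxabicyclo[3.2.1]octane-4-carboxylic acid | C/C(=C\[C@@H](C)Cc1ccccc1)CC[C@@]12CC[C@@](C(=O)OCC)(O1)[C@](O)(C(=O)O)[C@@H](C(=O)OCC)O2 | intermediate
24 | (1S,3S,4S,5R)-1-[(3E,5S)-3,5-dimethyl-6-phenylhex-3-en-1-yl]-4-hydroxy-2,8-dioxabicyclo[3.2.1]octane-3,4,5-tricarboxylic acid | C/C(=C\[C@@H](C)Cc1ccccc1)CC[C@@]12CC[C@@](C(=O)O)(O1)[C@](O)(C(=O)O)[C@@H](C(=O)O)O2 | target

## Step count and least certain steps

Total: 13 steps. Longest linear sequence: 13 steps (1 → 24); compounds 3, 6, 10, 12, 15 and 18 are purchased.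

**Step 11 (key step).** The most likely failure is loss of facial control. Approach of 18 syn to the silyloxy group leads into the C3,C4-diastereomeric series. This is made worse by partial loss of the labile trimethylsilyl group at 110 °C through silyl transfer to glyoxylate hydrate or oligomers, after which the free C5 hydroxyl can intercept the carbenoid or the ylide. The fallback changes the controlling group, not the conditions. From 16, silylation with Et3SiCl/imidazole/DMAP gives the triethylsilyl ether 1-tert-butyl 4-ethyl (3R)-2-diazo-3-[(6E,8S)-6,8-dimethyl-3-oxo-9-phenylnon-6-en-1-yl]-3-[(triethylsilyl)oxy]butanedioate F1. Its larger and more robust pseudoaxial group should shield the syn face better. The same ylide formation and cycloaddition gives the triethylsilyl cycloadduct F2. HF·pyridine in THF then removes the silyl group and returns to 21, which is isolated and taken through the acid treatment of step 12.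

**Step 9.** The most likely failure is insufficient enantiofacial discrimination, since the precedent is strongest for aryl keto esters and 14 is aliphatic. Because C5' is fixed, this appears as the C5 epimer. Lewis-acid-induced loss of N2 with 1,2-shift is a second concern. The fallback gives up catalyst control for separation. From 14, addition of 15 with DBU in MeCN gives 16 together with its 3S epimer, 1-tert-butyl 4-ethyl (3S)-2-diazo-3-[(6E,8S)-6,8-dimethyl-3-oxo-9-phenylnon-6-en-1-yl]-3-hydroxybutanedioate F3. The two are diastereomers and are separated by preparative HPLC on a chiral stationary phase, which returns pure 16.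

**Step 12.** The most likely failure is protonation of the trisubstituted alkene during the long exposure to strong acid, leading to double-bond migration, hydration or Friedel–Crafts closure onto the phenyl ring, together with an incomplete ketal equilibrium. The fallback replaces protic equilibration by an aprotic silyl-transfer transketalisation. From 20, catalytic Me3SiOTf in CH2Cl2 at −40 → 0 °C ionises the C1–O(C4) bond. The C5 silyl ether oxygen closes onto C1 while the silyl group passes to the C4 oxygen. This gives the C4 silyl ether of the 2,8-ketal, 4-tert-butyl 3,5-diethyl (1S,3S,4S,5R)-1-[(3E,5S)-3,5-dimethyl-6-phenylhex-3-en-1-yl]-4-[(trimethylsilyl)oxy]-2,8-dioxabicyclo[3.2.1]octane-3,4,5-tricarboxylate F4. A short treatment with TFA/CH2Cl2 at 0 °C then removes the tert-butyl and silyl groups and returns to 23.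

**Step 8.** The most likely failure is attack of the electrophilic iodine reagent on the electron-rich alkene, or acid-induced cyclodehydration of the 1,4-dicarbonyl product to a furoate. The fallback avoids sulfur altogether and starts from 11.
- Ethyl (tert-butyldimethylsilyloxy)acetate is converted with lithium diisopropylamide and Me3SiCl into the silyl ketene acetal 2-[(tert-butyldimethylsilyl)oxy]-1-ethoxy-1-[(trimethylsilyl)oxy]ethene F5.
- TiCl4-mediated Mukaiyama–Michael addition of it to 11 at −78 °C gives the α-silyloxy keto ester ethyl (8E,10S)-2-[(tert-butyldimethylsilyl)oxy]-8,10-dimethyl-5-oxo-11-phenylundec-8-enoate F6.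
- HF·pyridine gives the α-hydroxy keto ester ethyl (8E,10S)-2-hydroxy-8,10-dimethyl-5-oxo-11-phenylundec-8-enoate F7.
- Dess–Martin periodinane oxidises F7 to 14.

## Further compounds

F1 | step 11 | 1-tert-butyl 4-ethyl (3R)-2-diazo-3-[(6E,8S)-6,8-dimethyl-3-oxo-9-phenylnon-6-en-1-yl]-3-[(triethylsilyl)oxy]butanedioate | C/C(=C\[C@@H](C)Cc1ccccc1)CCC(=O)CC[C@](O[Si](CC)(CC)CC)(C(=O)OCC)C(=[N+]=[N-])C(=O)OC(C)(C)C
F2 | step 11 | 1-tert-butyl 2,7-diethyl (1S,2R,5S,7S)-5-[(3E,5S)-3,5-dimethyl-6-phenylhex-3-en-1-yl]-2-[(triethylsilyl)oxy]-6,8-dioxabicyclo[3.2.1]octane-1,2,7-tricarboxylate | C/C(=C\[C@@H](C)Cc1ccccc1)CC[C@@]12CC[C@](O[Si](CC)(CC)CC)(C(=O)OCC)[C@@](C(=O)OC(C)(C)C)(O1)[C@@H](C(=O)OCC)O2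
F3 | step 9 | 1-tert-butyl 4-ethyl (3S)-2-diazo-3-[(6E,8S)-6,8-dimethyl-3-oxo-9-phenylnon-6-en-1-yl]-3-hydroxybutanedioate | C/C(=C\[C@@H](C)Cc1ccccc1)CCC(=O)CC[C@@](O)(C(=O)OCC)C(=[N+]=[N-])C(=O)OC(C)(C)C
F4 | step 12 | 4-tert-butyl 3,5-diethyl (1S,3S,4S,5R)-1-[(3E,5S)-3,5-dimethyl-6-phenylhex-3-en-1-yl]-4-[(trimethylsilyl)oxy]-2,8-dioxabicyclo[3.2.1]octane-3,4,5-tricarboxylate | C/C(=C\[C@@H](C)Cc1ccccc1)CC[C@@]12CC[C@@](C(=O)OCC)(O1)[C@](O[Si](C)(C)C)(C(=O)OC(C)(C)C)[C@@H](C(=O)OCC)O2
F5 | step 8 | 2-[(tert-butyldimethylsilyl)oxy]-1-ethoxy-1-[(trimethylsilyl)oxy]ethene | CCOC(O[Si](C)(C)C)=CO[Si](C)(C)C(C)(C)C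
F6 | step 8 | ethyl (8E,10S)-2-[(tert-butyldimethylsilyl)oxy]-8,10-dimethyl-5-oxo-11-phenylundec-8-enoate (both C2 epimers) | C/C(=C\[C@@H](C)Cc1ccccc1)CCC(=O)CCC(O[Si](C)(C)C(C)(C)C)C(=O)OCC
F7 | step 8 | ethyl (8E,10S)-2-hydroxy-8,10-dimethyl-5-oxo-11-phenylundec-8-enoate (both C2 epimers) | C/C(=C\[C@@H](C)Cc1ccccc1)CCC(=O)CCC(O)C(=O)OCC
A1 | alternative 1 | acyclic C3 ester bearing the C5 allyl group, C4/C5 acetonide and three silyloxymethyl groups | C/C(=C\[C@@H](C)Cc1ccccc1)CCC(=O)O[C@H](CO[Si](C)(C)C(C)(C)C)[C@]1(CO[Si](C)(C)C(C)(C)C)OC(C)(C)O[C@@]1(CC=C)CO[Si](C)(C)C(C)(C)C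
A2 | alternative 1 | oxepene enol ether fused to the C4/C5 acetonide | C/C(=C\[C@@H](C)Cc1ccccc1)CCC1=CC[C@@]2(CO[Si](C)(C)C(C)(C)C)OC(C)(C)O[C@@]2(CO[Si](C)(C)C(C)(C)C)[C@@H](CO[Si](C)(C)C(C)(C)C)O1
A3 | alternative 2 | C1 mixed ketal (tetrahydrofuran through the C5 oxygen, methyl glycolate on C1) carrying the C4 keto ester | C/C(=C\[C@@H](C)Cc1ccccc1)CC[C@@]1(OCC(=O)OC)CC[C@@](C(=O)OC)(O1)C(=O)C(=O)OC
A4 | alternative 2 | trimethyl ester of 24 | C/C(=C\[C@@H](C)Cc1ccccc1)CC[C@@]12CC[C@@](C(=O)OC)(O1)[C@](O)(C(=O)OC)[C@@H](C(=O)OC)O2
A5 | alternative 3 | C5 diazo tri-tert-butyl ester with C4 silyl ether and the C1 acyl group on the C3 oxygen | C/C(=C\[C@@H](C)Cc1ccccc1)CCC(=O)O[C@H](C(=O)OC(C)(C)C)[C@@](O[Si](C)(C)C)(C(=O)OC(C)(C)C)C(=[N+]=[N-])C(=O)OC(C)(C)C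
A6 | alternative 3 | ethynyl p-tolyl sulfone | C#CS(=O)(=O)c1ccc(C)cc1
A7 | alternative 3 | 7-(p-tolylsulfonyl)-2,8-dioxabicyclo[3.2.1]oct-6-ene tri-tert-butyl ester | C/C(=C\[C@@H](C)Cc1ccccc1)CC[C@@]12C(S(=O)(=O)c3ccc(C)cc3)=C[C@@](C(=O)OC(C)(C)C)(O1)[C@](O[Si](C)(C)C)(C(=O)OC(C)(C)C)[C@@H](C(=O)OC(C)(C)C)O2
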